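The data were generated by integration for an exercise, and the scatter is random.

**The choice.** The reagent is the first charge to choose for the next flask: 0.700 equiv in noon, autumn and dawn, against 1.40 equiv in spring. Catalyst loading and the spacing of the portions are weighed after it.

| setting | violet | red | ochre | noon | spring | dawn | autumn |
|---|---|---|---|---|---|---|---|
| substrate | 0.050 M | 0.050 M | 0.050 M | 0.050 M | 0.050 M | 0.050 M | 0.050 M |
| reagent | 0.70 equiv (in portions, 4) | 0.70 equiv (in portions, 4) | 1.4 equiv (in portions, 4) | 0.700 equiv (in portions, 4) | 1.40 equiv (in portions, 4) | 0.700 equiv (in portions, 4) | 0.700 equiv (in portions, 4) |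
| free catalyst | 0.51 mol% | 1.7 mol% | 0.58 mol% | 0.58 mol% | 0.58 mol% | 2 mol% | 0.58 mol% |
| remark | run made earlier; portions every 25 min | run made earlier; portions every 25 min | run made earlier; portions every 25 min | the portions of reagent follow each other after 25 min, the first at the start | the portions of reagent follow each other after 8.0 min, the first at the start | the portions of reagent follow each other after 15 min, the first at the start | the portions of reagent follow each other after 8.0 min, the first at the start |
| time |  |  |  | 2.5 h | 2.5 h | 2.5 h | 2.5 h |

| run | time / min | product / % | substrate / % |
|---|---|---|---|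
| violet | 20.0 | 6 | 92 |
| violet | 40.0 | 18 | 85 |
| violet | 60.0 | 25 | 73 |
| violet | 80.0 | 36 | 67 |
| red | 6.00 | 6 | 94 |
| red | 15.0 | 11 | 87 |
| red | 30.0 | 24 | 76 |
| red | 80.0 | 54 | 46 |
| ochre | 20.0 | 11 | 87 |
| ochre | 40.0 | 31 | 66 |
| ochre | 60.0 | 52 | 46 |
| ochre | 80.0 | 64 | 29 |

(scatter of a reading: 2 percentage points)

1. all flasks from highest to lowest amount of product, in percent of the substrate charged, at 2.5 h (noon / spring / dawn / autumn)
2. the same order at 15 min (noon / spring / dawn / autumn)
3. the amount of product, in percent of the substrate charged of the flask you put first, at 2.5 h
4. the amount of product, in percent of the substrate charged of the flask you put last, at 2.5 h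

**The ceiling.** The earlier runs do not contradict one reagent per product, so that is assumed here. Then product cannot pass 70.0% in noon, autumn and dawn, where reagent is the limiting reagent, nor 100% in spring. This smaller of the charged equivalents and one, in percent of the substrate charged, is the product ceiling, P_max.

**Reaching it.** Ochre has spring's reagent and catalyst loading, so it shows how close spring may come. Between 60.0 min and 80.0 min ochre's substrate fell from 46% to 29%, which reads as a halving time τ of 30.0 min. Carried on to 2.5 h, that τ leaves about 5.77% of the substrate, so this reckoning puts spring near 94.2%. That reckoning takes the fall as first order, yet ochre's substrate fell in nearly even steps of 21 percentage points, 20 points and 17 points, so the figure for spring is a rough one.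

**The decision.** The next flask takes spring's charge, whose ceiling stands above that of the others. Noon is expected last: it has less catalyst than dawn, and its portions are spaced wider than those of dawn and autumn.

**The forecast.** The forecast gives spring > dawn > autumn > noon at 2.5 h and spring > dawn > autumn > noon at 15 min, with 86% for spring, lower than the reckoning here, on the suspicion of “a minor loss with excess reagent”, and 57% for noon.

**The result.** At 2.5 h the order is spring > dawn > autumn > noon, with 100% in spring and 63.6% in noon; at 15 min it is spring > dawn > autumn > noon.

    substrate + free catalyst → catalyst intermediate A (k = 140 M⁻¹ s⁻¹)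
    reagent + catalyst intermediate A ⇌ catalyst intermediate B (K = 10.0 M⁻¹, k = 2.10 M⁻¹ s⁻¹)
    catalyst intermediate B ⇌ by-product + catalyst intermediate C (K = 0.0640 M, k = 1.10 s⁻¹)
    catalyst intermediate C → free catalyst + product (k = 0.270 s⁻¹)

**Two flasks.** At 2.50 h spring stood at its ceiling of 100%, with substrate at 0%, 28.6% of its reagent left and free catalyst back at 100% of the catalyst charged. At the same time noon held 97.2% of its catalyst as catalyst intermediate A, the resting state, and 9.12% of its reagent, so P_max times the reagent spent gives 63.6%. Noon's recipe with 0.170 equiv of reagent has a ceiling of 17.0%; with 5.5% of that reagent left, it ended at 16.1%.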